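(The data are simulated with constants of no real substance; the scatter is artificial.)

At 0.333 h the target in the blue run is 17.2% of the pair target plus isomer of the product, and by 0.833 h it is 5.08%. After that the fraction scatters about a level, so the crossing from kinetic to thermodynamic control appears to lie near there.

| flask | starting material | solid reagent | remark | time |
|---|---|---|---|---|
| blue | 0.80 M | 0.72 M | the very flask that is asked about, followed so far |  |
| red | 0.54 M | 0.72 M | run made earlier |  |
| flask | 0.80 M | 0.720 M |  | 5.0 h |

- blue (time / h: target / %, isomer of the product / %): 0.333: 8.8, 42.4; 0.833: 3.1, 57.9; 1.50: 2.2, 59.3; 2.50: 2.7, 59.9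
- red (time / h: target / %, isomer of the product / %): 0.417: 6.4, 52.6; 1.33: 2.2, 60.4; 2.50: 1.6, 59.8; 4.00: 2.6, 61.0

(each reading ± 0.5 percentage points)

- target at 5.0 h, in percent of the starting material charged
- isomer of the product at 5.0 h, in percent of the starting material charged

The 5 later readings of both runs average 2.26% of target and 60.1% of isomer of the product. Their late fraction is 3.63%: this is the target share, the part of the pair that stays target once the pair stops moving. From above, the blue reading of target on its fall, 3.1%, gives a loose bound, itself subject to the scatter. Two standard errors of the mean tighten this reckoning to a bracket from 1.81% to 2.71%, with the isomer of the product near 60.1%.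

The forecast gives 2.4% of target and 60.3% of isomer of the product, noting that less starting material “barely alters the plateau”. Its target lies inside the bracket, above 1.81% and below 2.71%.

The flask gives 2.14% of target and 60.1% of isomer of the product at 5.0 h, a target share of 3.44%. The relaxation half-life of the pair by the step between them alone, 2.79 min, is short against that time.

    starting material → side product (k = 0.00120 s⁻¹)
    solid reagent ⇌ partner, rate k2*(cs2 - [partner]) while solid is left; crystals form when [partner] > cs2 (solubility = 0.540 M, k = 0.00430 s⁻¹)
    target ⇌ isomer of the product (K = 28.0, k = 0.00400 s⁻¹)
    partner + intermediate → target (k = 0.00620 M⁻¹ s⁻¹)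
    starting material ⇌ intermediate (K = 9.50, k = 0.00220 s⁻¹)

A neighbour flask is charged with solid reagent at 22.5% of the starting material instead of 90.0%. Its isomer of the product is 21.7%, and the target share read from the runs turns that into 0.817% of target; the neighbour holds 0.776%. Its pair is smaller than the flask's, and at the end the neighbour holds 9.95% of intermediate and 66.9% of side product.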